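The oxane ring (O1, C2 to C6) is cut at C3–C4 and C5–C6. The plan exploits three features: C6 is a formaldehyde-level carbon on O1, C4 and C5 lie beta and alpha to the carbinol carbon C7 (a latent aryl ketone), and C3 lies alpha to the side-chain CH2 (a latent carboxyl). An enantiopure 6-aryl-1,3-dioxan-4-one thus holds a C3 enolate and a masked C6 oxocarbenium ion in one temporary ring. With an aryl vinyl ketone and TiCl4 it should undergo Michael addition, acylal ionisation and enolate alkylation in one flask, which trades the dioxanone for the all-cis oxane and sets C3 and C5.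

Key step: step 6

Remark: locants follow the oxane of the target (O1, C2 aryl, C3 cinnamyl, C5 carbinol arm, C6 H2). C7 is the carbinol carbon and Piv is pivaloyl. Mono-tert-butyl malonate, 3-chloro-1-(4-hydroxyphenyl)propan-1-one and 4-acetoxystyrene are assumed to be commercial.

Step 1
Reactants: 1 4-hydroxybenzoic acid
Product: 2 4-(pivaloyloxy)benzoic acid
Conditions: PivCl, NaOH, H2O/THF, 0 °C; then aq. HCl
Reagents that add atoms: pivaloyl chloride, CC(C)(C)C(=O)Cl
Why: Schotten-Baumann acylation of the phenoxide installs an ester without alpha-hydrogens that lowers the donor power of the ring for the later Lewis-acid step.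

Step 2
Reactants: 2 4-(pivaloyloxy)benzoic acid; 3 mono-tert-butyl malonate
Product: 5 tert-butyl 3-oxo-3-[4-(pivaloyloxy)phenyl]propanoate, via acyl imidazolide 4 (not isolated)
Conditions: CDI, THF, rt; then 3, MgCl2, Et3N, MeCN, rt; aq. HCl
Reagents that add atoms: none
Why: Masamune-Brooks homologation, in which the magnesium malonate half-ester is C-acylated by the imidazolide and loses CO2, works under conditions mild enough for the aryl pivalate.

Step 3
Reactants: 5 tert-butyl 3-oxo-3-[4-(pivaloyloxy)phenyl]propanoate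
Product: 6 tert-butyl (3R)-3-hydroxy-3-[4-(pivaloyloxy)phenyl]propanoate
Conditions: H2 (50 bar), RuCl2[(S)-BINAP] (cat.), EtOH/CH2Cl2, 50 °C
Reagents that add atoms: none
Why: Noyori asymmetric hydrogenation of a beta-keto ester, in which chelation of the keto ester to the chiral ruthenium hydride differentiates the carbonyl faces, should set C2 as R with the (S)-ligand.

Step 4
Reactants: 6 tert-butyl (3R)-3-hydroxy-3-[4-(pivaloyloxy)phenyl]propanoate
Product: 8 4-[(4R)-6-oxo-1,3-dioxan-4-yl]phenyl pivalate, via hydroxy acid 7 (not isolated)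
Conditions: TFA, CH2Cl2, 0 °C to rt; evaporate; (CH2O)n, TsOH·H2O (cat.), 4 Å MS, CH2Cl2, reflux
Reagents that add atoms: paraformaldehyde (as formaldehyde), C=O
Why: Acidolysis of the tert-butyl ester followed by acid-catalysed acetalisation of the beta-hydroxy acid with formaldehyde closes the six-membered acylal without touching C2, and the electron-poor ring disfavours dehydration.

Step 5
Reactants: 9 3-chloro-1-(4-hydroxyphenyl)propan-1-one
Product: 11 4-acryloylphenyl pivalate, via chloro ketone pivalate 10 (not isolated)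
Conditions: PivCl, Et3N (2.5 equiv), BHT (trace), CH2Cl2, 0 °C to rt
Reagents that add atoms: pivaloyl chloride, CC(C)(C)C(=O)Cl
Why: O-acylation of the phenol and E1cB loss of HCl from the beta-chloro ketone run in the same flask and give the vinyl ketone, which is used fresh.

Step 6
Reactants: 8 4-[(4R)-6-oxo-1,3-dioxan-4-yl]phenyl pivalate; 11 4-acryloylphenyl pivalate
Product: 15 (2R,3S,5R)-2-[4-(pivaloyloxy)phenyl]-5-[4-(pivaloyloxy)benzoyl]oxane-3-carboxylic acid, via titanium enolate 12 (not isolated), via Michael adduct enolate 13 (not isolated), via oxocarbenium titanate 14 (not isolated)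
Conditions: TiCl4 (3 equiv), iPr2NEt (2.2 equiv), CH2Cl2, −78 °C; 11, −78 °C; then to −20 °C; aq. HCl
Reagents that add atoms: none
Why: Proposed new method: TiCl4 and iPr2NEt should convert 8 into the chlorotitanium enolate 12, whose C3 adds 1,4 to 11 (bond C3–C4); the resulting (Z)-titanium enolate 13 binds the lactone carbonyl, the acylal bond from C6 to the acyl oxygen ionises on warming to the oxocarbenium titanate 14, and C5 attacks C6 (bond C5–C6). The closest known reaction types are the Michael addition of chlorotitanium enolates to vinyl ketones and the TiCl4-promoted Mukaiyama-type substitution of the acyloxy group at the acetal carbon of 1,3-dioxan-4-ones by enol nucleophiles, merged here through an enone linchpin. The oxane closes in the 6-(enolexo)-endo-trig mode on the oxocarbenium ion while the dioxanone ring opens, so no strained bicycle has to form. C3 is controlled by the C2 aryl group of the ring enolate (attack anti to it gives the 5,6-trans dioxanone, which becomes the 2,3-cis oxane once C4 instead of the carboxyl carbon is the ring member), and C5 by the titanium atom that bridges carboxylate and enolate oxygen, so that closure runs through a chair with the C2 aryl group equatorial and both carbonyl arms axial on one face (3,5-cis). The step needs 1,4- over 1,2-addition, Michael addition before ionisation, C- over O-alkylation and an intact C2–O1 bond, which the unsubstituted vinyl ketone, the low ionising tendency of a formaldehyde acylal at −78 °C, the six- against eight-membered closure and the electron-poor pivaloyloxyaryl group should secure. Beta-elimination of O1 from 12 is held back because the endocyclic C2–O1 bond lies near the nodal plane of the ring enolate.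

Step 7
Reactants: 15 (2R,3S,5R)-2-[4-(pivaloyloxy)phenyl]-5-[4-(pivaloyloxy)benzoyl]oxane-3-carboxylic acid
Product: 16 4-[(2R,3R,5R)-3-(hydroxymethyl)-5-{(R)-hydroxy[4-(pivaloyloxy)phenyl]methyl}oxan-2-yl]phenyl pivalate
Conditions: 2-methyl-CBS-oxazaborolidine (0.2 equiv) of the hand that gives 16, BH3·SMe2 (5 equiv), THF, −20 °C to rt; MeOH
Reagents that add atoms: none
Why: In the CBS reduction the oxazaborolidine should deliver hydride to the ketone face that gives the (R)-carbinol C7 and so remove the epimerisable position next to C5, while excess borane reduces the carboxylic acid chemoselectively and leaves the hindered aryl pivalates.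

Step 8
Reactants: 16 4-[(2R,3R,5R)-3-(hydroxymethyl)-5-{(R)-hydroxy[4-(pivaloyloxy)phenyl]methyl}oxan-2-yl]phenyl pivalate
Product: 17 4-[(2R,3S,5R)-5-{(R)-hydroxy[4-(pivaloyloxy)phenyl]methyl}-3-(iodomethyl)oxan-2-yl]phenyl pivalate
Conditions: I2, PPh3, imidazole (1.05 equiv each), CH2Cl2, 0 °C
Reagents that add atoms: iodine, II
Why: In the Appel reaction the primary hydroxyl group is phosphonylated and displaced much faster than the hindered, electron-poor benzylic carbinol, and the SN2 step at the CH2 group touches no stereocentre.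

Step 9
Reactants: 17 4-[(2R,3S,5R)-5-{(R)-hydroxy[4-(pivaloyloxy)phenyl]methyl}-3-(iodomethyl)oxan-2-yl]phenyl pivalate; 18 4-acetoxystyrene
Product: 19 4-[(1E)-3-{(2R,3S,5R)-5-{(R)-hydroxy[4-(pivaloyloxy)phenyl]methyl}-2-[4-(pivaloyloxy)phenyl]oxan-3-yl}prop-1-en-1-yl]phenyl acetate
Conditions: 18 (3 equiv), Pd(OAc)2 (cat.), Xantphos, Cs2CO3, benzene, blue LED, rt
Reagents that add atoms: none
Why: In the visible-light-induced palladium-catalysed alkyl Heck reaction the excited zerovalent palladium complex abstracts iodine from 17, the primary radical adds to the CH2 terminus of 18, and beta-hydride elimination from the benzylic palladium species should give the conjugated (E)-alkene.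

Step 10
Reactants: 19 4-[(1E)-3-{(2R,3S,5R)-5-{(R)-hydroxy[4-(pivaloyloxy)phenyl]methyl}-2-[4-(pivaloyloxy)phenyl]oxan-3-yl}prop-1-en-1-yl]phenyl acetate
Product: 20 CNP0182155.1, 4-[(1E)-3-{(2R,3S,5R)-5-[(R)-hydroxy(4-hydroxyphenyl)methyl]-2-(4-hydroxyphenyl)oxan-3-yl}prop-1-en-1-yl]phenol
Conditions: K2CO3 (3.5 equiv), MeOH, 0 °C to rt; aq. NH4Cl
Reagents that add atoms: none
Why: Carbonate-mediated methanolysis (transesterification) of the three aryl esters, made labile by their phenoxide leaving groups, should free the phenols at a temperature at which neither benzylic C–O bond ionises.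

Compound list
1 | 4-hydroxybenzoic acid | OC(=O)c1ccc(O)cc1 | starting material
2 | 4-(pivaloyloxy)benzoic acid | CC(C)(C)C(=O)Oc1ccc(cc1)C(O)=O | intermediate
3 | mono-tert-butyl malonate | CC(C)(C)OC(=O)CC(O)=O | starting material
4 | 4-(1H-imidazole-1-carbonyl)phenyl pivalate | CC(C)(C)C(=O)Oc1ccc(cc1)C(=O)n1ccnc1 | intermediate
5 | tert-butyl 3-oxo-3-[4-(pivaloyloxy)phenyl]propanoate | CC(C)(C)OC(=O)CC(=O)c1ccc(OC(=O)C(C)(C)C)cc1 | intermediate
6 | tert-butyl (3R)-3-hydroxy-3-[4-(pivaloyloxy)phenyl]propanoate | O[C@H](CC(=O)OC(C)(C)C)c1ccc(OC(=O)C(C)(C)C)cc1 | intermediate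
7 | (3R)-3-hydroxy-3-[4-(pivaloyloxy)phenyl]propanoic acid | O[C@H](CC(O)=O)c1ccc(OC(=O)C(C)(C)C)cc1 | intermediate
8 | 4-[(4R)-6-oxo-1,3-dioxan-4-yl]phenyl pivalate | O=C1C[C@H](c2ccc(OC(=O)C(C)(C)C)cc2)OCO1 | intermediate
9 | 3-chloro-1-(4-hydroxyphenyl)propan-1-one | O=C(CCCl)c1ccc(O)cc1 | starting material
10 | 4-(3-chloropropanoyl)phenyl pivalate | CC(C)(C)C(=O)Oc1ccc(cc1)C(=O)CCCl | intermediate
11 | 4-acryloylphenyl pivalate | C=CC(=O)c1ccc(OC(=O)C(C)(C)C)cc1 | intermediate
12 | trichlorotitanium enolate of 8 | Cl[Ti](Cl)(Cl)OC1=C[C@H](c2ccc(OC(=O)C(C)(C)C)cc2)OCO1 | intermediate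
13 | trichlorotitanium (Z)-enolate of the (5S,6R), 5,6-trans Michael adduct of 8 and 11 | O=C1[C@@H](C/C=C(\O[Ti](Cl)(Cl)Cl)c2ccc(OC(=O)C(C)(C)C)cc2)[C@H](c2ccc(OC(=O)C(C)(C)C)cc2)OCO1 | intermediate
14 | ring-opened O1=C6 oxocarbenium ion whose carboxylate and (Z)-enolate oxygen are bridged by a trichlorotitanate | C=[O+][C@@H](c1ccc(OC(=O)C(C)(C)C)cc1)[C@@H]1C/C=C(c2ccc(OC(=O)C(C)(C)C)cc2)\O[Ti-](Cl)(Cl)(Cl)OC1=O | intermediate
15 | (2R,3S,5R)-2-[4-(pivaloyloxy)phenyl]-5-[4-(pivaloyloxy)benzoyl]oxane-3-carboxylic acid (all three substituents cis) | OC(=O)[C@H]1C[C@@H](C(=O)c2ccc(OC(=O)C(C)(C)C)cc2)CO[C@H]1c1ccc(OC(=O)C(C)(C)C)cc1 | intermediate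
16 | 4-[(2R,3R,5R)-3-(hydroxymethyl)-5-{(R)-hydroxy[4-(pivaloyloxy)phenyl]methyl}oxan-2-yl]phenyl pivalate | OC[C@H]1C[C@@H]([C@@H](O)c2ccc(OC(=O)C(C)(C)C)cc2)CO[C@H]1c1ccc(OC(=O)C(C)(C)C)cc1 | intermediate
17 | 4-[(2R,3S,5R)-5-{(R)-hydroxy[4-(pivaloyloxy)phenyl]methyl}-3-(iodomethyl)oxan-2-yl]phenyl pivalate | IC[C@H]1C[C@@H]([C@@H](O)c2ccc(OC(=O)C(C)(C)C)cc2)CO[C@H]1c1ccc(OC(=O)C(C)(C)C)cc1 | intermediate
18 | 4-acetoxystyrene | CC(=O)Oc1ccc(C=C)cc1 | starting material
19 | acetate bis-pivalate of the target, (2R,3S,5R), (R)-carbinol, (E)-alkene | CC(=O)Oc1ccc(/C=C/C[C@H]2C[C@@H]([C@@H](O)c3ccc(OC(=O)C(C)(C)C)cc3)CO[C@H]2c2ccc(OC(=O)C(C)(C)C)cc2)cc1 | intermediate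
20 | CNP0182155.1 | Oc1ccc(/C=C/C[C@H]2C[C@@H]([C@@H](O)c3ccc(O)cc3)CO[C@H]2c2ccc(O)cc2)cc1 | target

Total step count: 10. Longest linear sequence: 9 (steps 1 to 4 and 6 to 10).

Steps most likely to fail

For step 6, which bears the label, three things may go wrong.
- The acylal may ionise before the Michael addition, so that the oxocarbenium ion is consumed by intermolecular attack of the enolate.
- The vinyl ketone may polymerise.
- The closure may run without the titanium bridge, so that facial control at C5 is lost or C5 epimerises afterwards.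

For step 7, catalyst control may not override the facial bias of the alpha-branched ketone. Lactonisation of the new carbinol onto the activated acid may also stall the acid reduction. The fallback replaces mismatched catalyst control by matched reduction and late inversion. It sets out from 15 and returns at 20.
- The enantiomeric oxazaborolidine with BH3·SMe2 should give the (7S)-diol F1.
- Appel iodination gives the (7S)-iodide F2.
- The alkyl Heck reaction with 18 gives the (7S)-styrene F3.
- A Mitsunobu reaction (PPh3, DIAD, 4-nitrobenzoic acid) inverts the only free hydroxyl group to the (7R)-4-nitrobenzoate F4. The electron-poor ring favours clean SN2 displacement.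
- K2CO3 in MeOH then cleaves all four ester groups to give 20.

For step 9, the primary radical may abstract the C7 hydrogen by 1,5-transfer. The free carbinol may also displace iodide under the basic conditions before the radical is trapped by the styrene. The fallback replaces the radical Heck process by a polar organozinc coupling. It sets out from 17 and returns at 19.
- TESCl and imidazole give the triethylsilyl ether F5.
- Zinc dust and LiCl in THF give the alkylzinc iodide F6.
- Commercial 4-acetoxycinnamic acid is converted by a catalytic Hunsdiecker reaction (NBS, LiOAc, MeCN/H2O) into (E)-4-(2-bromovinyl)phenyl acetate F7.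
- A Negishi coupling of F6 with F7 (Pd(PPh3)4, THF, rt), with retention of alkene geometry, gives the silyl ether F8.
- HF·pyridine removes the silyl group to give 19.

Further compounds
F1 | step 7 | (7S)-epimer of diol 16 | OC[C@H]1C[C@@H]([C@H](O)c2ccc(OC(=O)C(C)(C)C)cc2)CO[C@H]1c1ccc(OC(=O)C(C)(C)C)cc1
F2 | step 7 | (7S)-epimer of iodide 17 | IC[C@H]1C[C@@H]([C@H](O)c2ccc(OC(=O)C(C)(C)C)cc2)CO[C@H]1c1ccc(OC(=O)C(C)(C)C)cc1
F3 | step 7 | (7S)-epimer of 19 | CC(=O)Oc1ccc(/C=C/C[C@H]2C[C@@H]([C@H](O)c3ccc(OC(=O)C(C)(C)C)cc3)CO[C@H]2c2ccc(OC(=O)C(C)(C)C)cc2)cc1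
F4 | step 7 | (7R)-4-nitrobenzoate of 19 | CC(=O)Oc1ccc(/C=C/C[C@H]2C[C@@H]([C@@H](OC(=O)c3ccc(cc3)[N+]([O-])=O)c3ccc(OC(=O)C(C)(C)C)cc3)CO[C@H]2c2ccc(OC(=O)C(C)(C)C)cc2)cc1
F5 | step 9 | triethylsilyl ether of iodide 17 | IC[C@H]1C[C@@H]([C@@H](O[Si](CC)(CC)CC)c2ccc(OC(=O)C(C)(C)C)cc2)CO[C@H]1c1ccc(OC(=O)C(C)(C)C)cc1
F6 | step 9 | alkylzinc iodide from F5 | I[Zn]C[C@H]1C[C@@H]([C@@H](O[Si](CC)(CC)CC)c2ccc(OC(=O)C(C)(C)C)cc2)CO[C@H]1c1ccc(OC(=O)C(C)(C)C)cc1
F7 | step 9 | (E)-4-(2-bromovinyl)phenyl acetate | CC(=O)Oc1ccc(/C=C/Br)cc1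
F8 | step 9 | triethylsilyl ether of 19 | CC(=O)Oc1ccc(/C=C/C[C@H]2C[C@@H]([C@@H](O[Si](CC)(CC)CC)c3ccc(OC(=O)C(C)(C)C)cc3)CO[C@H]2c2ccc(OC(=O)C(C)(C)C)cc2)cc1
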